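## Retrosynthetic overview
1. Both rings of the target are closed in the last flask from an acyclic, fully halogenated C1–C3 farnesane chain. The cyclohexane (C1–C6 bond) forms first and the oxane (O–C11 bond) last.
2. Cyclohexane: bromine-assisted ionisation of a C1 triflate, ring closure by the (6E)-alkene, and capture of C7 by the C8 acetate. This anti addition sets C6 and C7 and gives a transient dioxolanylium ring.
3. Oxane: hydrolysis frees the C7 hydroxyl, which closes by 6-endo bromoetherification onto the prenyl alkene and sets C10.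
4. The C2-Br/C3-Cl pair comes from catalytic enantioselective bromochlorination of the (2Z)-allylic alcohol. C8 comes from a Keck allylation of an enal, and the prenyl end from cross-metathesis.
5. Carbon sources are neryl acetate, allyltributylstannane, 2-methylbut-2-ene and acetic anhydride.

Assumption: atom labels follow the farnesane chain (cyclohexane = C1–C6, oxane = O plus C7–C11). The antipode of the Schiff-base ligand in step 5 is the one that delivers the 2R,3R adduct.

## Route

Step 1
Reactants: 1 neryl acetate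
Product: 2 (2Z,6E)-8-oxoneryl acetate
Conditions: SeO2 (1.1 equiv), 95% EtOH, reflux, 2 h
Reagents that add atoms: selenium dioxide O=[Se]=O
Why: Riley allylic oxidation (ene reaction, then [2,3]-sigmatropic shift) attacks only the (E)-methyl of the electron-rich terminal isopropylidene group because the 2,3-alkene is deactivated by its allylic acetate, so the (6E)-enal forms with the 2Z geometry untouched.

Step 2
Reactants: 2 (2Z,6E)-8-oxoneryl acetate; 3 allyltributylstannane
Product: 4 (2Z,6E,8S)-8-hydroxy-3,7-dimethylundeca-2,6,10-trien-1-yl acetate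
Conditions: (S)-BINOL (20 mol %), Ti(OiPr)4 (10 mol %), 4 Å MS, CH2Cl2, −20 °C; aq NaHCO3
Reagents that add atoms: none
Why: In the Keck asymmetric allylation the (S)-BINOL–Ti(IV) Lewis acid exposes one aldehyde face to 1,2-addition of the stannane, which sets C8 as S (the same facial sense that gives S alcohols from aldehydes whose residue outranks allyl), and the ester is inert.

Step 3
Reactants: 4 (2Z,6E,8S)-8-hydroxy-3,7-dimethylundeca-2,6,10-trien-1-yl acetate
Product: 5 (2Z,6E,8S)-3,7-dimethylundeca-2,6,10-triene-1,8-diyl diacetate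
Conditions: Ac2O, Et3N, DMAP (cat.), CH2Cl2, 0 °C to rt
Reagents that add atoms: acetic anhydride CC(=O)OC(C)=O
Why: DMAP-catalysed acylation installs the acetate of the target on O8 without touching the C8–O bond, so the configuration is retained.

Step 4
Reactants: 5 (2Z,6E,8S)-3,7-dimethylundeca-2,6,10-triene-1,8-diyl diacetate
Product: 6 (2Z,6E,8S)-1-hydroxy-3,7-dimethylundeca-2,6,10-trien-8-yl acetate
Conditions: K2CO3 (0.2 equiv), MeOH, −10 °C, stopped when 5 is consumed
Reagents that add atoms: none
Why: In this chemoselective Zemplén-type transesterification the unhindered primary allylic acetate is methanolysed about an order of magnitude faster than the secondary acetate next to the trisubstituted alkene, so only C1–OH is freed.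

Step 5
Reactants: 6 (2Z,6E,8S)-1-hydroxy-3,7-dimethylundeca-2,6,10-trien-8-yl acetate
Product: 7 (2R,3R,6E,8S)-2-bromo-3-chloro-1-hydroxy-3,7-dimethylundeca-6,10-dien-8-yl acetate
Conditions: NBS (1.05 equiv), ClTi(OiPr)3 (1.1 equiv), chiral tridentate amino-alcohol salicylaldimine ligand (20 mol %), hexanes, −20 °C
Reagents that add atoms: N-bromosuccinimide O=C1CCC(=O)N1Br; chlorotitanium triisopropoxide CC(C)O[Ti](Cl)(OC(C)C)OC(C)C
Why: In this titanium/Schiff-base-catalysed enantioselective bromochlorination of an allylic alcohol the substrate binds titanium as its alkoxide, so only the 2,3-alkene reacts (the 6,7-alkene is deactivated by its allylic acetate and the vinyl group is monosubstituted), Br+ adds to the catalyst-selected face, and titanium-bound chloride opens the bromiranium ion at tertiary C3, so that anti addition to the Z alkene gives the 2R,3R pair.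

Step 6
Reactants: 7 (2R,3R,6E,8S)-2-bromo-3-chloro-1-hydroxy-3,7-dimethylundeca-6,10-dien-8-yl acetate; 8 2-methylbut-2-ene
Product: 9 (2R,3R,6E,8S)-2-bromo-3-chloro-1-hydroxy-3,7,11-trimethyldodeca-6,10-dien-8-yl acetate
Conditions: Grubbs II (5 mol %), 8 (excess, co-solvent), CH2Cl2, 40 °C
Reagents that add atoms: none
Why: Olefin cross-metathesis of the terminal (type I) alkene with excess 2-methylbut-2-ene exchanges =CH2 for =CMe2, while the trisubstituted 6,7-alkene, the alkyl halides, the alcohol and all stereocentres are untouched.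

Step 7
Reactants: 9 (2R,3R,6E,8S)-2-bromo-3-chloro-1-hydroxy-3,7,11-trimethyldodeca-6,10-dien-8-yl acetate
Product: 14 acetylcaespitol, via primary triflate 10 (not isolated), via dioxolanylium triflate 11 (not isolated), via tertiary acetate 12 (not isolated), via hydroxy acetate 13 (not isolated)
Conditions: Tf2O, 2,6-di-tert-butyl-4-methylpyridine, CH2Cl2, −78 °C; dry HFIP (to 2 mM), −20 °C to rt; H2O (5 equiv), K2CO3, rt; NBS (1.05 equiv), 0 °C
Reagents that add atoms: triflic anhydride O=S(=O)(OS(=O)(=O)C(F)(F)F)C(F)(F)F (its atoms stay only in 10 and 11); water O; N-bromosuccinimide O=C1CCC(=O)N1Br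
Why: Proposed new method: the β-bromo primary triflate 10 ionises in HFIP with anchimeric assistance from the C2 bromine, the (6E)-alkene attacks C1 anti to bromine, which forces Br (and hence Cl and the C7 arm) into equatorial positions of a chair and sets 6R, and the C8 acetate carbonyl, which sits on the opposite alkene face in the A(1,3)-minimised rotamer, closes on C7 in the same anti addition to set 7S and give 11; water then opens 11, carbonate moves the acyl group of 12 to the less hindered O8 to give 13, and NBS triggers a Markovnikov 6-endo bromoetherification by the C7 hydroxyl through the chair that keeps the cyclohexyl group and bromine equatorial to set 10S; the closest known reaction types are halonium-initiated cation–π cyclisation started by HFIP solvolysis of a vicinal bromo/leaving-group pair, Woodward–Prévost acetoxonium capture, and bromoetherification.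

## Compound list
1 | neryl acetate, (2Z)-3,7-dimethylocta-2,6-dien-1-yl acetate | CC(C)=CCC/C(C)=C\COC(C)=O | starting material
2 | (2Z,6E)-3,7-dimethyl-8-oxoocta-2,6-dien-1-yl acetate | CC(=O)OC/C=C(C)\CC/C=C(C)/C=O | intermediate
3 | allyltributylstannane | C=CC[Sn](CCCC)(CCCC)CCCC | starting material
4 | (2Z,6E,8S)-8-hydroxy-3,7-dimethylundeca-2,6,10-trien-1-yl acetate | CC(=O)OC/C=C(C)\CC/C=C(C)/[C@@H](O)CC=C | intermediate
5 | (2Z,6E,8S)-3,7-dimethylundeca-2,6,10-triene-1,8-diyl diacetate | CC(=O)OC/C=C(C)\CC/C=C(C)/[C@@H](OC(C)=O)CC=C | intermediate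
6 | (2Z,6E,8S)-1-hydroxy-3,7-dimethylundeca-2,6,10-trien-8-yl acetate | OC/C=C(C)\CC/C=C(C)/[C@@H](OC(C)=O)CC=C | intermediate
7 | (2R,3R,6E,8S)-2-bromo-3-chloro-1-hydroxy-3,7-dimethylundeca-6,10-dien-8-yl acetate | OC[C@@H](Br)[C@](C)(Cl)CC/C=C(C)/[C@@H](OC(C)=O)CC=C | intermediate
8 | 2-methylbut-2-ene | CC=C(C)C | starting material
9 | (2R,3R,6E,8S)-2-bromo-3-chloro-1-hydroxy-3,7,11-trimethyldodeca-6,10-dien-8-yl acetate | OC[C@@H](Br)[C@](C)(Cl)CC/C=C(C)/[C@@H](OC(C)=O)CC=C(C)C | intermediate
10 | (2R,3R,6E,8S)-2-bromo-3-chloro-3,7,11-trimethyl-1-(trifluoromethylsulfonyloxy)dodeca-6,10-dien-8-yl acetate | O=S(=O)(OC[C@@H](Br)[C@](C)(Cl)CC/C=C(C)/[C@@H](OC(C)=O)CC=C(C)C)C(F)(F)F | intermediate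
11 | (4S,5S)-4-[(1R,3R,4R)-3-bromo-4-chloro-4-methylcyclohexyl]-2,4-dimethyl-5-(3-methylbut-2-en-1-yl)-1,3-dioxolan-2-ylium triflate | CC1=[O+][C@@H](CC=C(C)C)[C@@](C)(O1)[C@@H]2CC[C@@](C)(Cl)[C@H](Br)C2.[O-]S(=O)(=O)C(F)(F)F | intermediate
12 | (2S,3S)-2-[(1R,3R,4R)-3-bromo-4-chloro-4-methylcyclohexyl]-3-hydroxy-6-methylhept-5-en-2-yl acetate | O[C@@H](CC=C(C)C)[C@@](C)(OC(C)=O)[C@@H]1CC[C@@](C)(Cl)[C@H](Br)C1 | intermediate
13 | (2S,3S)-2-[(1R,3R,4R)-3-bromo-4-chloro-4-methylcyclohexyl]-2-hydroxy-6-methylhept-5-en-3-yl acetate | CC(=O)O[C@@H](CC=C(C)C)[C@@](C)(O)[C@@H]1CC[C@@](C)(Cl)[C@H](Br)C1 | intermediate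
14 | acetylcaespitol, (2S,3S,5S)-5-bromo-2-[(1R,3R,4R)-3-bromo-4-chloro-4-methylcyclohexyl]-2,6,6-trimethyloxan-3-yl acetate | CC(=O)O[C@H]1C[C@H](Br)C(C)(C)O[C@@]1(C)[C@@H]1CC[C@@](C)(Cl)[C@H](Br)C1 | target

## Step count and risks
Total step count: 7. Longest linear sequence: 7 (1 → 2 → 4 → 5 → 6 → 7 → 9 → 14).

**Step 7 (highest risk).**
- The deactivated 6,7-alkene may be too slow for the C1 electrophile.
- Attack at C2 would give a five-membered ring.
- Br+ could transfer to the prenyl alkene, or the tertiary chloride could solvolyse.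
- The last stage could divert to 5-exo closure.

The fallback moves the ring halogens to the end and closes the carbocycle through a classical neryl-type allyl cation. It sets out from 6 and comes back at 14. Cross-metathesis of 6 with 8 (Grubbs II) gives (2Z,6E,8S)-8-acetoxyfarnesol F1. Catalytic Ca(NTf2)2/Bu4NPF6 in HFIP at 0 °C ionises the allylic alcohol. The 6E-alkene then closes the ring, the acetate captures C7, and the liberated water opens the acetoxonium ion. After carbonate equilibration this gives the cyclohexenyl hydroxy acetate F2. NBS in HFIP closes the bromo-oxane F3.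

Direct BrCl addition to such a 4-substituted 1-methylcyclohexene follows the Fürst–Plattner rule and would give the trans-diaxial adduct with both halogen centres wrong. The halogens are therefore introduced with reversed polarity. NCS in aqueous acetone gives the trans-diaxial chlorohydrin F4. TMSBr in CH2Cl2 at −40 °C turns the tertiary alcohol into the diaxial bromochloride F5. Heating in toluene at 110 °C then brings about the diaxial-to-diequatorial 1,2-dihalide interchange (type I dyotropic shift), which inverts both centres and gives 14.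

**Step 5.** The enantioselectivity or chemoselectivity on a Z-configured polyene substrate may be insufficient. The fallback gives up catalyst control and relies on C8 being homochiral already. It sets out from 6 and comes back at 7. Ligand-free, titanium-directed bromochlorination (ClTi(OiPr)3, NBS, hexanes) keeps the site and regioselectivity. It gives 7 together with the (2S,3S,8S)-bromochloride F6. The two are diastereomers and are separated by preparative HPLC.

**Step 4.** Discrimination between the two acetates may be poor. The fallback avoids a diacetate altogether. It sets out from 4 and comes back at 6. Full methanolysis of 4 (K2CO3, MeOH, rt) gives the trienediol F7. TBSCl/imidazole at −20 °C silylates only the primary hydroxyl to give the silyl ether F8. Ac2O/DMAP gives the silyl ether acetate F9, and HF·pyridine in THF releases 6.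

## Further compounds
F1 | step 7 | (2Z,6E,8S)-1-hydroxy-3,7,11-trimethyldodeca-2,6,10-trien-8-yl acetate | OC/C=C(C)\CC/C=C(C)/[C@@H](OC(C)=O)CC=C(C)C
F2 | step 7 | (2S,3S)-2-hydroxy-6-methyl-2-[(1R)-4-methylcyclohex-3-en-1-yl]hept-5-en-3-yl acetate | CC(=O)O[C@@H](CC=C(C)C)[C@@](C)(O)[C@@H]1CCC(C)=CC1
F3 | step 7 | (2S,3S,5S)-5-bromo-2,6,6-trimethyl-2-[(1R)-4-methylcyclohex-3-en-1-yl]oxan-3-yl acetate | CC(=O)O[C@H]1C[C@H](Br)C(C)(C)O[C@@]1(C)[C@@H]1CCC(C)=CC1
F4 | step 7 | (2S,3S,5S)-5-bromo-2-[(1R,3S,4S)-3-chloro-4-hydroxy-4-methylcyclohexyl]-2,6,6-trimethyloxan-3-yl acetate | CC(=O)O[C@H]1C[C@H](Br)C(C)(C)O[C@@]1(C)[C@@H]1CC[C@@](O)(C)[C@@H](Cl)C1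
F5 | step 7 | (2S,3S,5S)-5-bromo-2-[(1R,3S,4S)-4-bromo-3-chloro-4-methylcyclohexyl]-2,6,6-trimethyloxan-3-yl acetate | CC(=O)O[C@H]1C[C@H](Br)C(C)(C)O[C@@]1(C)[C@@H]1CC[C@@](Br)(C)[C@@H](Cl)C1
F6 | step 5 | (2S,3S,6E,8S)-2-bromo-3-chloro-1-hydroxy-3,7-dimethylundeca-6,10-dien-8-yl acetate | OC[C@H](Br)[C@@](C)(Cl)CC/C=C(C)/[C@@H](OC(C)=O)CC=C
F7 | step 4 | (2Z,6E,8S)-3,7-dimethylundeca-2,6,10-triene-1,8-diol | OC/C=C(C)\CC/C=C(C)/[C@@H](O)CC=C
F8 | step 4 | (2Z,6E,8S)-1-(tert-butyldimethylsilyloxy)-3,7-dimethylundeca-2,6,10-trien-8-ol | CC(C)(C)[Si](C)(C)OC/C=C(C)\CC/C=C(C)/[C@@H](O)CC=C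
F9 | step 4 | (2Z,6E,8S)-1-(tert-butyldimethylsilyloxy)-3,7-dimethylundeca-2,6,10-trien-8-yl acetate | CC(C)(C)[Si](C)(C)OC/C=C(C)\CC/C=C(C)/[C@@H](OC(C)=O)CC=C
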